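# Proposed total synthesis of CNP0018313.0 with ring D built by a cyclobutenone–ynol ether benzannulation

## Analysis of the target

The target (36) is a linear pentamer of oxygenated benzene rings, lettered A to E from the 3,5-dihydroxyphenoxy end, joined by four diaryl ether oxygens and carrying eleven free phenolic hydroxyls. In each ring, position 1 is the carbon whose ether oxygen points toward ring A. Ring A is 1,3,5-trioxygenated, and rings B to E are each 1,2,3,5-tetraoxygenated: B has ether oxygens on B1 (to A) and B6 (to C) and hydroxyls on B2 and B4; C has ether oxygens on C1 and C4 and hydroxyls on C2 and C6; D has ether oxygens on D1 (to C) and D6 (to E) and hydroxyls on D2 and D4; E has its ether oxygen on E1 and hydroxyls on E2, E4 and E6. There is no stereocentre and the diaryl ether axes rotate freely, so the problem is purely one of regiochemistry. The free undecaphenol is very polar and is oxidised by air, above all in base, so every hydroxyl should travel as an alkyl ether and be released in the last step. The synthesis is hard because each ether link ends on a carbon flanked by two oxygen substituents (B1, C1, D1, E1), the rings are too electron-rich for unassisted nucleophilic aromatic substitution, and eleven near-equivalent oxygens must be told apart. The most crowded site is ring D, where D2, D1 and D6 are three adjacent oxygenated carbons and D1 and D6 both carry aryl ethers. The strategy rests on the pattern of ring D, read as D1(OAr), D2(OH), D3(H), D4(OH), D5(H), D6(OAr): it divides into three two-carbon units, D1–D2, D3–D4 and D5–D6, each of which can arrive from an open-chain piece with its oxygen already attached.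

## Retrosynthetic reasoning

**36 to 35.** The eleven O–alkyl bonds are cut last (ten O–methyl and the O–ethyl on D4). Small alkyl ethers keep all intermediates lipophilic and inert to oxidation, and one Lewis-acid dealkylation releases them together. The forward step only has to break alkyl–oxygen bonds, because the four diaryl ether oxygens offer no sp3 carbon for attack.

**35 to 33 and 34.** The A1–O bond is cut. A1 is the only ether carbon in the molecule without an ortho substituent, and ring A is available as bromide 34. The hindered partner (the B1 hydroxyl of 33) is then the nucleophile and the unhindered one the electrophile, which is the favourable polarity for a copper-catalysed Ullmann etherification.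

**33 to 31 to 27 and 30.** The B1 hydroxyl is traced back to a formyl group (Dakin oxidation). With that formyl group in place the B6–O bond can be cut by nucleophilic aromatic substitution, phenol 27 displacing the fluorine of aldehyde 30. Ring B is otherwise too electron-rich to be attacked; the formyl group first activates B6 and then becomes the oxygen B1 needs. Aldehyde 30 goes back to fluoroarene 28 by formylation.

**27 to 26 to 25.** Two protecting-group changes lie between trimer phenol 27 and the product of the ring construction. The C1 oxygen is carried as a benzyl ether, the only group in the route removed by hydrogenolysis, so exactly one oxygen is unmasked. The D2 hydroxyl that the ring construction leaves free in 25 is capped as a methyl ether in 26 so that it cannot compete with the C1 hydroxyl later.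

**25 to 19 and 20 (key disconnection).** Ring D is taken apart at D2–D3 and D4–D5, giving cyclobutenone 19 and ethoxyacetylene 20; in the forward direction the D1–D2 bond is broken and re-formed. The cut is made here because ring D is where coupling chemistry is weakest: D1 lies between two oxygenated carbons and would have to be etherified next to the D6 aryl ether. In 19 the two aryloxy groups already sit on adjacent carbons and the carbonyl oxygen is the future D2 hydroxyl; 20 supplies D3, D4 and the D4 oxygen. The forward reaction has to open 19 to a vinylketene, trap it with 20 in the right orientation and electrocyclise, which is what a Danheiser benzannulation does.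

**19 to 8 and 17.** The four-membered ring is cut at its 1–2 and 3–4 bonds (carbonyl carbon = 1) into aryloxyketene 18, generated from acid chloride 8, and ethynyl ether 17. Each aryl ether oxygen then rides on its own two-carbon piece: D2 and D1 come from 8, D5 and D6 from 17. The forward (2+2) cycloaddition must join the ketene carbonyl carbon to the unsubstituted alkyne carbon.

**8 to 7 to 4 and 5; 4 to 2 to 1.** The acid chloride comes from acid 7, and the O–CH2 bond of 7 is cut to phenol 4 and bromoacetate 5. Phenol 4 goes back through a Dakin oxidation to benzylated aldehyde 2 and syringaldehyde 1, whose substitution pattern is exactly that of ring C.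

**17 to 14 to 11 and 12; 11 to 9.** The alkyne of 17 is traced to dichlorovinyl ether 14, and its O–C(sp2) bond is cut to phenol 11 and trichloroethylene 12, which supplies D5 and D6. Phenol 11 comes from aldehyde 9 by Dakin oxidation, so ring E enters with all four oxygens in place.

## Alternatives that were turned down

**Alternative 1:** Ring A of the protected pentamer A1 (ring A as a methyl 4-hydroxy-2-methoxy-6-aryloxybenzoate) would be cut at A4–A5 and A6–A1, back to the aryloxypropiolate A2 of a B–C–D–E tetramer and the silyloxy diene A3. In the forward step A3 adds (4+2) to A2 with its unsubstituted terminus on the oxygen-bearing alkyne carbon, and the adduct aromatises by expelling one methoxy group as the alcohol.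
- For it: the regiochemistry of the cycloaddition is dependable and the aromatisation irreversible. The bond from ring A to the crowded B1 oxygen is made without a copper coupling; on that one point it is stronger than step 15 of the chosen route.
- Against it: ring A is the only unhindered ring and can be bought as 34, so the key step is spent on the easiest ring. The whole tetramer, with three crowded ether links, must first be assembled by other means. A2 is a donor-substituted alkyne, hence a sluggish dienophile, and must be made late on a di-ortho-substituted phenol of the kind of 33. The ester carbon that steers the cycloaddition must then be removed by saponification and decarboxylation.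
- Comparison: the chosen strategy builds the ring where ether coupling is weakest and leaves ring A to one coupling step.

**Alternative 2:** Ring B of hydroquinone A4 would be opened at B4–B5, back to the 4-hydroxy-4-(1-aryloxyvinyl)cyclobutenone A5, itself the adduct of a lithiated vinyl ether of ring C and a cyclobutenedione monoether. On heating, A5 opens to a dienylketene that closes onto the vinyl terminus and tautomerises.
- For it: the thermolysis is unimolecular and of a thoroughly explored type, so it does not depend on trapping a ketene with a volatile partner; on that point it is safer than step 9. It also brings in the B6 ether oxygen on the vinyl ether and marks the B2 oxygen (isopropyl) apart from B1 and B4 (free).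
- Against it: the B1 oxygen must still be arylated with ring A at a di-ortho-substituted hydroxyl, after the two hydroxyls of an air-sensitive hydroquinone have been told apart. α-Lithiation of an aryl vinyl ether of an electron-rich ring competes with ring lithiation. Above all, the C–D–E portion with the two most crowded links (C4–O–D1 and D6–O–E1) is untouched and must still be made by coupling.
- Comparison: both strategies use the same kind of electrocyclic cascade, but the chosen one applies it to the ring where both ether oxygens (on D1 and D6) arrive with the fragments, so no C–O bond is made on the new ring.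

**Alternative 3:** Ring E of isophthalate A6 would be cut at E2–E3 and E5–E6, back to aryloxymalonate A7 (ring D oxygen on the malonate carbon) and ketodiester A8. In the forward step both α-carbons of A8 are acylated by the two ester groups of A7 in a double Claisen condensation, and the cyclic triketone enolises to the phloroglucinol ring.
- For it: very cheap open-chain materials; all three ring E hydroxyls arise from carbonyl groups; the D6–O–E1 oxygen is attached by simple alkylation at the malonate stage; no strained or thermally labile intermediate is involved. In cost of materials it is stronger than the chosen route.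
- Against it: malonate esters are poor acyl donors, and A7 has an acidic C–H that is deprotonated first, which shuts its esters down, while A8 condenses readily with itself. The two ester groups on E3 and E5 must be removed again and the three new hydroxyls re-protected before further coupling. The ring made is a terminal ring whose oxygenation pattern can be bought (9), so the demanding links at D1 and around ring B still need conventional couplings.
- Comparison: the chosen strategy spends its ring construction on interior ring D and takes ring E from 9 in three routine steps.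

Key step: step 9

Remark: compounds 19, 22 and 24 are racemic; their single stereocentres vanish on aromatisation, so only double-bond geometry is specified for the transient intermediates.

## Route

Step 1
Reactants: 1 syringaldehyde (4-hydroxy-3,5-dimethoxybenzaldehyde)
Product: 2 4-(benzyloxy)-3,5-dimethoxybenzaldehyde
Conditions: BnBr, K2CO3, DMF, rt
Reagents that add atoms: benzyl bromide, BrCc1ccccc1
Why: Williamson O-benzylation of the acidic 4-hydroxyl; benzyl is the one group in the route cleaved by hydrogenolysis, so it marks the oxygen (later on C1) that must be freed alone.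

Step 2
Reactants: 2 4-(benzyloxy)-3,5-dimethoxybenzaldehyde
Product: 4 4-(benzyloxy)-3,5-dimethoxyphenol, via aryl formate 3 (not isolated)
Conditions: mCPBA, CH2Cl2, 0 °C to rt; aq NaHCO3 wash; then K2CO3, MeOH, rt
Reagents that add atoms: meta-chloroperoxybenzoic acid (mCPBA), OOC(=O)c1cccc(Cl)c1
Why: Dakin-type Baeyer–Villiger oxidation of an electron-rich benzaldehyde, the para-alkoxy group favouring aryl migration, followed by methanolysis of the formate.

Step 3
Reactants: 4 4-(benzyloxy)-3,5-dimethoxyphenol; 5 ethyl bromoacetate
Product: 7 2-[4-(benzyloxy)-3,5-dimethoxyphenoxy]acetic acid, via ethyl ester 6 (not isolated)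
Conditions: K2CO3, acetone, reflux; then LiOH, THF–H2O, rt; aq HCl
Reagents that add atoms: lithium hydroxide, [Li+].[OH-]
Why: Williamson alkylation of the phenoxide by the α-bromo ester and saponification; the two carbons introduced become D1 and D2 of ring D.

Step 4
Reactants: 7 2-[4-(benzyloxy)-3,5-dimethoxyphenoxy]acetic acid
Product: 8 2-[4-(benzyloxy)-3,5-dimethoxyphenoxy]acetyl chloride
Conditions: (COCl)2, DMF (cat.), CH2Cl2, 0 °C to rt; evaporate, use crude at once
Reagents that add atoms: oxalyl chloride, ClC(=O)C(=O)Cl
Why: Acid chloride formation through the catalytic chloroiminium species under mild, volatile-by-product conditions; immediate use forestalls Friedel–Crafts closure onto the activated ring.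

Step 5
Reactants: 9 2,4,6-trimethoxybenzaldehyde
Product: 11 2,4,6-trimethoxyphenol, via aryl formate 10 (not isolated)
Conditions: mCPBA, CH2Cl2, 0 °C to rt; aq NaHCO3 wash; then K2CO3, MeOH, rt
Reagents that add atoms: meta-chloroperoxybenzoic acid (mCPBA), OOC(=O)c1cccc(Cl)c1
Why: Dakin-type Baeyer–Villiger oxidation as in step 2; two ortho and one para methoxy group make aryl migration strongly preferred.

Step 6
Reactants: 11 2,4,6-trimethoxyphenol; 12 trichloroethylene
Product: 14 2-{[(E)-1,2-dichloroethenyl]oxy}-1,3,5-trimethoxybenzene, via dichloroacetylene 13 (not isolated)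
Conditions: K2CO3, DMF, 70 °C
Reagents that add atoms: none
Why: Base eliminates HCl from trichloroethylene and the phenoxide adds anti to the resulting dichloroacetylene, giving the (E)-dichlorovinyl ether; this is the standard first half of the ynol ether synthesis from phenols.

Step 7
Reactants: 14 2-{[(E)-1,2-dichloroethenyl]oxy}-1,3,5-trimethoxybenzene
Product: 17 2-(ethynyloxy)-1,3,5-trimethoxybenzene, via chloroethynyl ether 15 (not isolated), via lithium acetylide 16 (not isolated)
Conditions: n-BuLi (2.5 equiv), Et2O, −78 to −40 °C; then H2O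
Reagents that add atoms: none
Why: Deprotonation and β-elimination give the chloroalkyne, chlorine–lithium exchange gives the acetylide, and the quench protonates it; the low temperature suppresses ring lithiation and the two ortho-methoxy groups shield the ynol ether from self-addition.

Step 8
Reactants: 8 2-[4-(benzyloxy)-3,5-dimethoxyphenoxy]acetyl chloride; 17 2-(ethynyloxy)-1,3,5-trimethoxybenzene
Product: 19 4-[4-(benzyloxy)-3,5-dimethoxyphenoxy]-3-(2,4,6-trimethoxyphenoxy)cyclobut-2-en-1-one (racemic), via aryloxyketene 18 (not isolated)
Conditions: Et3N, CH2Cl2, 0 °C to rt, slow addition of 8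
Reagents that add atoms: none
Why: Dehydrochlorination gives the aryloxyketene, which adds (2+2) to the ynol ether as ketenes from acid chlorides do with alkoxyacetylenes. The ketene carbonyl carbon bonds to the nucleophilic unsubstituted alkyne carbon, so the ring E oxygen ends on carbon 3 and the ring C oxygen on carbon 4; the carbon-4 stereocentre is racemic and is destroyed in step 9.

Step 9
Reactants: 19 4-[4-(benzyloxy)-3,5-dimethoxyphenoxy]-3-(2,4,6-trimethoxyphenoxy)cyclobut-2-en-1-one; 20 ethoxyacetylene
Product: 25 2-[4-(benzyloxy)-3,5-dimethoxyphenoxy]-5-ethoxy-3-(2,4,6-trimethoxyphenoxy)phenol, via vinylketene 21 (not isolated), via vinylcyclobutenone 22 (not isolated), via dienylketene 23 (not isolated), via cyclohexadienone 24 (not isolated)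
Conditions: 20 (3 equiv), toluene, 80 °C, sealed tube
Reagents that add atoms: none
Why: Heating opens 19 by conrotatory four-electron electrocyclic cleavage of its 1–4 bond, the 4-aryloxy donor turning outward, to give vinylketene 21. The ketene adds (2+2) to 20, its carbonyl carbon bonding to the unsubstituted alkyne carbon (bond D2–D3) and its α-carbon to the ethoxy-bearing carbon (bond D4–D5), giving 22. Cyclobutenone 22 opens to dienylketene 23, and ring D is closed by thermal disrotatory six-electron electrocyclisation that joins the ketene carbon to the terminal CH(OAr) carbon (bond D1–D2); the resulting cyclohexadienone 24 tautomerises irreversibly to phenol 25. The closest known reaction type is the Danheiser benzannulation of cyclobutenones with alkoxy- and siloxyacetylenes, which gives resorcinol monoethers by this same cascade; the 3,4-bis(aryloxy) pattern is an untried member of that class. No stereocentre is formed in the product, since the sp3 carbons of 19, 22 and 24 all become aromatic carbons. The selectivity needed is regiochemical: the polarised ynol ether places the ethoxy group meta to the new hydroxyl (on D4), and the fixed 3,4-relationship of the aryloxy groups in 19 places the ring C oxygen on D1 next to that hydroxyl and the ring E oxygen on D6. Because cyclobutenone opening is reversible, only the dienylketene with the vinyl group turned inward is drained by the electrocyclisation. An excess of 20 in a closed vessel keeps bimolecular capture ahead of ketene dimerisation, and the moderate temperature stays below that at which 20 fragments.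

Step 10
Reactants: 25 2-[4-(benzyloxy)-3,5-dimethoxyphenoxy]-5-ethoxy-3-(2,4,6-trimethoxyphenoxy)phenol
Product: 26 2-{2-[4-(benzyloxy)-3,5-dimethoxyphenoxy]-5-ethoxy-3-methoxyphenoxy}-1,3,5-trimethoxybenzene
Conditions: MeI, K2CO3, DMF, rt
Reagents that add atoms: iodomethane, CI
Why: Williamson methylation of the only free phenol (on D2), so that it cannot compete with the C1 hydroxyl in steps 13 and 15.

Step 11
Reactants: 26 2-{2-[4-(benzyloxy)-3,5-dimethoxyphenoxy]-5-ethoxy-3-methoxyphenoxy}-1,3,5-trimethoxybenzene
Product: 27 4-[4-ethoxy-2-methoxy-6-(2,4,6-trimethoxyphenoxy)phenoxy]-2,6-dimethoxyphenol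
Conditions: H2 (1 atm), Pd/C, EtOAc–MeOH, rt
Reagents that add atoms: none
Why: Hydrogenolysis of the single benzyl ether; diaryl ethers and alkyl aryl ethers are inert, so only the C1 hydroxyl is released.

Step 12
Reactants: 28 1-fluoro-3,5-dimethoxybenzene
Product: 30 2-fluoro-4,6-dimethoxybenzaldehyde, via iminium salt 29 (not isolated)
Conditions: POCl3, DMF, 0 to 60 °C; then H2O
Reagents that add atoms: N,N-dimethylformamide, CN(C)C=O; water, O
Why: Vilsmeier–Haack formylation; attack should favour the carbon between fluorine and methoxy (para to the other methoxy), as with the chloro and bromo analogues, because the position between the two methoxy groups is more hindered. The minor regioisomer would be removed by chromatography.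

Step 13
Reactants: 27 4-[4-ethoxy-2-methoxy-6-(2,4,6-trimethoxyphenoxy)phenoxy]-2,6-dimethoxyphenol; 30 2-fluoro-4,6-dimethoxybenzaldehyde
Product: 31 2-{4-[4-ethoxy-2-methoxy-6-(2,4,6-trimethoxyphenoxy)phenoxy]-2,6-dimethoxyphenoxy}-4,6-dimethoxybenzaldehyde
Conditions: Cs2CO3, DMSO, 100 °C
Reagents that add atoms: none
Why: Nucleophilic aromatic substitution of fluoride ortho to the formyl group, which stabilises the Meisenheimer adduct; the methoxy groups are meta to fluorine and do not oppose attack at that carbon.

Step 14
Reactants: 31 2-{4-[4-ethoxy-2-methoxy-6-(2,4,6-trimethoxyphenoxy)phenoxy]-2,6-dimethoxyphenoxy}-4,6-dimethoxybenzaldehyde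
Product: 33 2-{4-[4-ethoxy-2-methoxy-6-(2,4,6-trimethoxyphenoxy)phenoxy]-2,6-dimethoxyphenoxy}-4,6-dimethoxyphenol, via aryl formate 32 (not isolated)
Conditions: mCPBA, CH2Cl2, 0 °C to rt; aq NaHCO3 wash; then K2CO3, MeOH, rt
Reagents that add atoms: meta-chloroperoxybenzoic acid (mCPBA), OOC(=O)c1cccc(Cl)c1
Why: Dakin-type Baeyer–Villiger oxidation of a 2,4,6-trioxygenated benzaldehyde; the formyl group that activated step 13 becomes the B1 hydroxyl, and the fast aryl migration at 0 °C should outpace oxidation of the other electron-rich rings.

Step 15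
Reactants: 33 2-{4-[4-ethoxy-2-methoxy-6-(2,4,6-trimethoxyphenoxy)phenoxy]-2,6-dimethoxyphenoxy}-4,6-dimethoxyphenol; 34 1-bromo-3,5-dimethoxybenzene
Product: 35 2-{2-[4-[2-(3,5-dimethoxyphenoxy)-3,5-dimethoxyphenoxy]-3,5-dimethoxyphenoxy]-5-ethoxy-3-methoxyphenoxy}-1,3,5-trimethoxybenzene
Conditions: CuI (cat.), picolinic acid, K3PO4, DMSO, 100 °C
Reagents that add atoms: none
Why: Ullmann diaryl ether synthesis with a CuI–picolinic acid catalyst, a system suited to di-ortho-substituted phenols; the bromide is unhindered and its methoxy groups are meta to bromine.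

Step 16
Reactants: 35 2-{2-[4-[2-(3,5-dimethoxyphenoxy)-3,5-dimethoxyphenoxy]-3,5-dimethoxyphenoxy]-5-ethoxy-3-methoxyphenoxy}-1,3,5-trimethoxybenzene
Product: 36 2-{2-[4-[2-(3,5-dihydroxyphenoxy)-3,5-dihydroxyphenoxy]-3,5-dihydroxyphenoxy]-3,5-dihydroxyphenoxy}benzene-1,3,5-triol (CNP0018313.0)
Conditions: BBr3 (excess), CH2Cl2, −78 °C to rt, argon; then H2O
Reagents that add atoms: none
Why: Lewis-acid dealkylation: boron binds each ether oxygen and bromide attacks the methyl or ethyl carbon; the diaryl ether bonds offer no sp3 carbon and survive, and the aryl borates are hydrolysed on aqueous work-up under inert gas.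

## Compound list

1 | syringaldehyde | COc1cc(C=O)cc(OC)c1O | starting material
2 | 4-(benzyloxy)-3,5-dimethoxybenzaldehyde | COc1cc(C=O)cc(OC)c1OCc1ccccc1 | intermediate
3 | 4-(benzyloxy)-3,5-dimethoxyphenyl formate (not isolated) | COc1cc(OC=O)cc(OC)c1OCc1ccccc1 | intermediate
4 | 4-(benzyloxy)-3,5-dimethoxyphenol | COc1cc(O)cc(OC)c1OCc1ccccc1 | intermediate
5 | ethyl bromoacetate | CCOC(=O)CBr | starting material
6 | ethyl 2-[4-(benzyloxy)-3,5-dimethoxyphenoxy]acetate (not isolated) | CCOC(=O)COc1cc(OC)c(OCc2ccccc2)c(OC)c1 | intermediate
7 | 2-[4-(benzyloxy)-3,5-dimethoxyphenoxy]acetic acid | OC(=O)COc1cc(OC)c(OCc2ccccc2)c(OC)c1 | intermediate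
8 | 2-[4-(benzyloxy)-3,5-dimethoxyphenoxy]acetyl chloride | ClC(=O)COc1cc(OC)c(OCc2ccccc2)c(OC)c1 | intermediate
9 | 2,4,6-trimethoxybenzaldehyde | COc1cc(OC)c(C=O)c(OC)c1 | starting material
10 | 2,4,6-trimethoxyphenyl formate (not isolated) | COc1cc(OC)c(OC=O)c(OC)c1 | intermediate
11 | 2,4,6-trimethoxyphenol | COc1cc(OC)c(O)c(OC)c1 | intermediate
12 | trichloroethylene | ClC=C(Cl)Cl | starting material
13 | dichloroacetylene (not isolated) | ClC#CCl | intermediate
14 | 2-{[(E)-1,2-dichloroethenyl]oxy}-1,3,5-trimethoxybenzene | Cl/C=C(/Cl)Oc1c(OC)cc(OC)cc1OC | intermediate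
15 | 2-[(chloroethynyl)oxy]-1,3,5-trimethoxybenzene (not isolated) | ClC#COc1c(OC)cc(OC)cc1OC | intermediate
16 | lithium (2,4,6-trimethoxyphenoxy)acetylide (not isolated) | [Li]C#COc1c(OC)cc(OC)cc1OC | intermediate
17 | 2-(ethynyloxy)-1,3,5-trimethoxybenzene | C#COc1c(OC)cc(OC)cc1OC | intermediate
18 | [4-(benzyloxy)-3,5-dimethoxyphenoxy]ketene (not isolated) | O=C=COc1cc(OC)c(OCc2ccccc2)c(OC)c1 | intermediate
19 | 4-[4-(benzyloxy)-3,5-dimethoxyphenoxy]-3-(2,4,6-trimethoxyphenoxy)cyclobut-2-en-1-one (racemic) | O=C1C=C(Oc2c(OC)cc(OC)cc2OC)C1Oc1cc(OC)c(OCc2ccccc2)c(OC)c1 | intermediate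
20 | ethoxyacetylene | CCOC#C | starting material
21 | (3Z)-4-[4-(benzyloxy)-3,5-dimethoxyphenoxy]-3-(2,4,6-trimethoxyphenoxy)buta-1,3-dien-1-one (not isolated) | O=C=C/C(Oc1c(OC)cc(OC)cc1OC)=C/Oc1cc(OC)c(OCc2ccccc2)c(OC)c1 | intermediate
22 | 3-ethoxy-4-{(Z)-2-[4-(benzyloxy)-3,5-dimethoxyphenoxy]-1-(2,4,6-trimethoxyphenoxy)ethenyl}cyclobut-2-en-1-one (racemic, not isolated) | CCOC1=CC(=O)C1/C(Oc1c(OC)cc(OC)cc1OC)=C/Oc1cc(OC)c(OCc2ccccc2)c(OC)c1 | intermediate
23 | (3E,5Z)-6-[4-(benzyloxy)-3,5-dimethoxyphenoxy]-3-ethoxy-5-(2,4,6-trimethoxyphenoxy)hexa-1,3,5-trien-1-one (not isolated) | O=C=C/C(OCC)=C\C(Oc1c(OC)cc(OC)cc1OC)=C\Oc1cc(OC)c(OCc2ccccc2)c(OC)c1 | intermediate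
24 | 6-[4-(benzyloxy)-3,5-dimethoxyphenoxy]-3-ethoxy-5-(2,4,6-trimethoxyphenoxy)cyclohexa-2,4-dien-1-one (racemic, not isolated) | CCOC1=CC(=O)C(Oc2cc(OC)c(OCc3ccccc3)c(OC)c2)C(Oc2c(OC)cc(OC)cc2OC)=C1 | intermediate
25 | 2-[4-(benzyloxy)-3,5-dimethoxyphenoxy]-5-ethoxy-3-(2,4,6-trimethoxyphenoxy)phenol | CCOc1cc(O)c(Oc2cc(OC)c(OCc3ccccc3)c(OC)c2)c(Oc2c(OC)cc(OC)cc2OC)c1 | intermediate
26 | 2-{2-[4-(benzyloxy)-3,5-dimethoxyphenoxy]-5-ethoxy-3-methoxyphenoxy}-1,3,5-trimethoxybenzene | CCOc1cc(OC)c(Oc2cc(OC)c(OCc3ccccc3)c(OC)c2)c(Oc2c(OC)cc(OC)cc2OC)c1 | intermediate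
27 | 4-[4-ethoxy-2-methoxy-6-(2,4,6-trimethoxyphenoxy)phenoxy]-2,6-dimethoxyphenol | CCOc1cc(OC)c(Oc2cc(OC)c(O)c(OC)c2)c(Oc2c(OC)cc(OC)cc2OC)c1 | intermediate
28 | 1-fluoro-3,5-dimethoxybenzene | COc1cc(F)cc(OC)c1 | starting material
29 | N-[(2-fluoro-4,6-dimethoxyphenyl)methylidene]-N-methylmethanaminium dichlorophosphate (not isolated) | C[N+](C)=Cc1c(F)cc(OC)cc1OC.[O-]P(=O)(Cl)Cl | intermediate
30 | 2-fluoro-4,6-dimethoxybenzaldehyde | COc1cc(F)c(C=O)c(OC)c1 | intermediate
31 | 2-{4-[4-ethoxy-2-methoxy-6-(2,4,6-trimethoxyphenoxy)phenoxy]-2,6-dimethoxyphenoxy}-4,6-dimethoxybenzaldehyde | COc1cc(OC)c(C=O)c(Oc2c(OC)cc(Oc3c(OC)cc(OCC)cc3Oc3c(OC)cc(OC)cc3OC)cc2OC)c1 | intermediate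
32 | 2-{4-[4-ethoxy-2-methoxy-6-(2,4,6-trimethoxyphenoxy)phenoxy]-2,6-dimethoxyphenoxy}-4,6-dimethoxyphenyl formate (not isolated) | COc1cc(OC)c(OC=O)c(Oc2c(OC)cc(Oc3c(OC)cc(OCC)cc3Oc3c(OC)cc(OC)cc3OC)cc2OC)c1 | intermediate
33 | 2-{4-[4-ethoxy-2-methoxy-6-(2,4,6-trimethoxyphenoxy)phenoxy]-2,6-dimethoxyphenoxy}-4,6-dimethoxyphenol | COc1cc(OC)c(O)c(Oc2c(OC)cc(Oc3c(OC)cc(OCC)cc3Oc3c(OC)cc(OC)cc3OC)cc2OC)c1 | intermediate
34 | 1-bromo-3,5-dimethoxybenzene | COc1cc(Br)cc(OC)c1 | starting material
35 | 2-{2-[4-[2-(3,5-dimethoxyphenoxy)-3,5-dimethoxyphenoxy]-3,5-dimethoxyphenoxy]-5-ethoxy-3-methoxyphenoxy}-1,3,5-trimethoxybenzene | COc1cc(OC)cc(Oc2c(OC)cc(OC)cc2Oc2c(OC)cc(Oc3c(OC)cc(OCC)cc3Oc3c(OC)cc(OC)cc3OC)cc2OC)c1 | intermediate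
36 | 2-{2-[4-[2-(3,5-dihydroxyphenoxy)-3,5-dihydroxyphenoxy]-3,5-dihydroxyphenoxy]-3,5-dihydroxyphenoxy}benzene-1,3,5-triol (CNP0018313.0) | Oc1cc(O)cc(Oc2c(O)cc(O)cc2Oc2c(O)cc(Oc3c(O)cc(O)cc3Oc3c(O)cc(O)cc3O)cc2O)c1 | target

## Step count and least certain steps

Total step count: 16. Longest linear sequence: 12 steps (steps 1, 2, 3, 4, 8, 9, 10, 11, 13, 14, 15, 16).

**Step 9 (key step).** The most likely failure is loss of the vinylketene before capture. The (2+2) addition to a volatile ynol ether is bimolecular, so ketene dimerisation and acylation of the product phenol compete. The vinylogous-ester stabilisation of 19 may also push the ring opening up to temperatures at which 20 itself fragments. The fallback gives up the ring construction and returns to ether chemistry on a preformed arene; it sets out from phenol 11 and comes back at 26. Purchased 2,6-difluoro-4-hydroxybenzaldehyde F1 would be O-ethylated (EtI, K2CO3, DMF) to 4-ethoxy-2,6-difluorobenzaldehyde F2. Nucleophilic aromatic substitution by 11 (K2CO3, DMF, 60 °C) should replace one fluorine and give 4-ethoxy-2-fluoro-6-(2,4,6-trimethoxyphenoxy)benzaldehyde F3, and NaOMe in MeOH–THF should replace the second to give 4-ethoxy-2-methoxy-6-(2,4,6-trimethoxyphenoxy)benzaldehyde F4. Dakin oxidation as in step 2, through 4-ethoxy-2-methoxy-6-(2,4,6-trimethoxyphenoxy)phenyl formate F5, would give 4-ethoxy-2-methoxy-6-(2,4,6-trimethoxyphenoxy)phenol F6. Separately, purchased 4-bromo-2,6-dimethoxyphenol F7 would be benzylated (BnBr, K2CO3) to 2-(benzyloxy)-5-bromo-1,3-dimethoxybenzene F8. Ullmann coupling of F6 with F8 (CuI, picolinic acid, K3PO4, DMSO, 100 °C) would give 26. The price is a copper coupling at the di-ortho-substituted D1 hydroxyl, which the benzannulation avoids.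

**Step 8.** Ketene dimerisation and amine-induced oligomerisation may outrun the cycloaddition, because an aryl ynol ether is a weaker nucleophile than an alkyl one. The vinylogous aryl ester of 19 may also suffer addition–elimination by chloride or amine. The fallback avoids a free ketene; it sets out from 8 and 17 and comes back at 19. Acid chloride 8 with Me2NH would give N,N-dimethyl-2-[4-(benzyloxy)-3,5-dimethoxyphenoxy]acetamide F9. Tf2O and 2,4,6-collidine in CH2Cl2 would convert it into the keteniminium triflate F10, which does not dimerise and is more electrophilic than the ketene. Its (2+2) addition to 17, with the same orientation, would give the cyclobuteniminium triflate F11, and aqueous NaHCO3 would hydrolyse this to 19.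

**Step 13.** Substitution may be slow, because the formyl group of 30 is deactivated by two methoxy donors and the phenoxide of 27 is flanked by two methoxy groups. Prolonged heating in base then invites degradation of the aldehyde and O-demethylation by phenoxide. The fallback replaces nucleophilic aromatic substitution by copper catalysis; it sets out from 27 and comes back at 31. Ullmann coupling of 27 with purchased 2-bromo-4,6-dimethoxybenzaldehyde F12 (CuI, picolinic acid, K3PO4, DMSO, 90 °C), where the ortho-formyl group assists the coupling, would give 31 directly.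

**Step 15.** C–O bond formation may stall at a phenol flanked by a methoxy and an aryloxy group, so that hydrodebromination of 34 and oxidative decay of the electron-rich phenoxide take over. The fallback changes the aryl donor and the mechanism; it sets out from 33 and comes back at 35. Chan–Lam coupling of 33 with purchased (3,5-dimethoxyphenyl)boronic acid F13 (Cu(OAc)2, pyridine, 4 Å molecular sieves, CH2Cl2, air, rt) would give 35 under conditions that tolerate di-ortho-substituted phenols.

**Step 16.** Dealkylation may stop short as partly cleaved, insoluble aryl borates precipitate, and the free undecaphenol may be oxidised by air during work-up and chromatography. The fallback changes how the product is isolated; it sets out from 35 and comes back at 36. The crude product of the BBr3 treatment would be peracetylated (Ac2O, pyridine) to the undecaacetate F14, which is stable and can be chromatographed on silica and separated from incompletely dealkylated material. Acid methanolysis (HCl in degassed MeOH, rt) would then release 36 without exposure to base.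

## Further compounds

F1 | step 9 | 2,6-difluoro-4-hydroxybenzaldehyde (purchased) | O=Cc1c(F)cc(O)cc1F
F2 | step 9 | 4-ethoxy-2,6-difluorobenzaldehyde | CCOc1cc(F)c(C=O)c(F)c1
F3 | step 9 | 4-ethoxy-2-fluoro-6-(2,4,6-trimethoxyphenoxy)benzaldehyde | CCOc1cc(F)c(C=O)c(Oc2c(OC)cc(OC)cc2OC)c1
F4 | step 9 | 4-ethoxy-2-methoxy-6-(2,4,6-trimethoxyphenoxy)benzaldehyde | CCOc1cc(OC)c(C=O)c(Oc2c(OC)cc(OC)cc2OC)c1
F5 | step 9 | 4-ethoxy-2-methoxy-6-(2,4,6-trimethoxyphenoxy)phenyl formate | CCOc1cc(OC)c(OC=O)c(Oc2c(OC)cc(OC)cc2OC)c1
F6 | step 9 | 4-ethoxy-2-methoxy-6-(2,4,6-trimethoxyphenoxy)phenol | CCOc1cc(OC)c(O)c(Oc2c(OC)cc(OC)cc2OC)c1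
F7 | step 9 | 4-bromo-2,6-dimethoxyphenol (purchased) | COc1cc(Br)cc(OC)c1O
F8 | step 9 | 2-(benzyloxy)-5-bromo-1,3-dimethoxybenzene | COc1cc(Br)cc(OC)c1OCc1ccccc1
F9 | step 8 | N,N-dimethyl-2-[4-(benzyloxy)-3,5-dimethoxyphenoxy]acetamide | CN(C)C(=O)COc1cc(OC)c(OCc2ccccc2)c(OC)c1
F10 | step 8 | N-{2-[4-(benzyloxy)-3,5-dimethoxyphenoxy]ethenylidene}-N-methylmethanaminium trifluoromethanesulfonate | C[N+](C)=C=COc1cc(OC)c(OCc2ccccc2)c(OC)c1.[O-]S(=O)(=O)C(F)(F)F
F11 | step 8 | N-{4-[4-(benzyloxy)-3,5-dimethoxyphenoxy]-3-(2,4,6-trimethoxyphenoxy)cyclobut-2-en-1-ylidene}-N-methylmethanaminium trifluoromethanesulfonate (racemic) | C[N+](C)=C1C=C(Oc2c(OC)cc(OC)cc2OC)C1Oc1cc(OC)c(OCc2ccccc2)c(OC)c1.[O-]S(=O)(=O)C(F)(F)F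
F12 | step 13 | 2-bromo-4,6-dimethoxybenzaldehyde (purchased) | COc1cc(Br)c(C=O)c(OC)c1
F13 | step 15 | (3,5-dimethoxyphenyl)boronic acid (purchased) | COc1cc(OC)cc(B(O)O)c1
F14 | step 16 | undecaacetate of 36 | CC(=O)Oc1cc(OC(C)=O)cc(Oc2c(OC(C)=O)cc(OC(C)=O)cc2Oc2c(OC(C)=O)cc(Oc3c(OC(C)=O)cc(OC(C)=O)cc3Oc3c(OC(C)=O)cc(OC(C)=O)cc3OC(C)=O)cc2OC(C)=O)c1
A1 | alternative 1 | protected pentamer with ring A as methyl 4-hydroxy-2-methoxy-6-aryloxybenzoate | COC(=O)c1c(OC)cc(O)cc1Oc1c(OC)cc(OC)cc1Oc1c(OC)cc(Oc2c(OC)cc(OC)cc2Oc2c(OC)cc(OC)cc2OC)cc1OC
A2 | alternative 1 | methyl 3-aryloxypropiolate of the permethylated B–C–D–E tetramer | COC(=O)C#COc1c(OC)cc(OC)cc1Oc1c(OC)cc(Oc2c(OC)cc(OC)cc2Oc2c(OC)cc(OC)cc2OC)cc1OC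
A3 | alternative 1 | 1,1-dimethoxy-3-(trimethylsilyloxy)buta-1,3-diene | COC(OC)=CC(=C)O[Si](C)(C)C
A4 | alternative 2 | 2-(4-benzyloxy-2,6-dimethoxyphenoxy)-6-isopropoxybenzene-1,4-diol | CC(C)Oc1cc(O)cc(Oc2c(OC)cc(OCc3ccccc3)cc2OC)c1O
A5 | alternative 2 | 4-hydroxy-4-[1-(4-benzyloxy-2,6-dimethoxyphenoxy)ethenyl]-3-isopropoxycyclobut-2-en-1-one (racemic) | CC(C)OC1=CC(=O)C1(O)C(=C)Oc1c(OC)cc(OCc2ccccc2)cc1OC
A6 | alternative 3 | dimethyl 5-(2-benzyloxy-3,5-dimethoxyphenoxy)-2,4,6-trihydroxyisophthalate | COC(=O)c1c(O)c(C(=O)OC)c(O)c(Oc2cc(OC)cc(OC)c2OCc2ccccc2)c1O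
A7 | alternative 3 | dimethyl 2-(2-benzyloxy-3,5-dimethoxyphenoxy)malonate | COC(=O)C(Oc1cc(OC)cc(OC)c1OCc1ccccc1)C(=O)OC
A8 | alternative 3 | dimethyl 3-oxopentanedioate | COC(=O)CC(=O)CC(=O)OC
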